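In the red run, at 35 °C, X already reads 0% after 2.00 h. From then on Z falls while J rises, ending at 73.2% and 26.9%, so you are watching Z pass slowly into J.

Let s be the share Z/(Z+J), and k the part of Z turning into J each hour. If k stays constant, s = exp(−kt), and kt counts the lifetimes spent. The last red reading gives k = 0.0125 /h at 35 °C. That is a lifetime of 79.9 h, much longer than the 2.00 h by which X reads 0%, so this is the rate-limiting step for J. Does the comparison drift as J builds up? At 15.0 h this k predicts 82.9%, and the readings give 83.1%, so no drift shows within the scatter. I assume k holds at ash's lower charge of X.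

| flask | X | Z | temperature | remark | time |
|---|---|---|---|---|---|
| green | 0.25 M | 5 mM | 10 °C | run made earlier |  |
| red | 1 M | 5 mM | 35 °C | run made earlier |  |
| ash | 0.50 M | 5.00 mM | 35 °C |  | 30 h |
| oak | 0.50 M | 5.00 mM | 55 °C |  | 30 h |
| elm | 0.50 M | 5.00 mM | 15 °C |  | 30 h |

| run | time / h | Z / % | J / % | X / % |
|---|---|---|---|---|
| green | 6.00 | 103.8 | 0.4 | 0.3 |
| green | 10.0 | 101.5 | 0 | 0.1 |
| green | 15.0 | 102.0 | 0.8 | 1.2 |
| green | 20.0 | 100.6 | 0 | 0 |
| green | 30.0 | 100.8 | 1.4 | 0 |
| green | 48.0 | 99.8 | 1.0 | 0.6 |
| green | 96.0 | 99.3 | 2.5 | 0 |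
| red | 2.00 | 97.8 | 2.6 | 0 |
| red | 3.00 | 94.6 | 3.5 | 0.4 |
| red | 4.00 | 96.4 | 5.3 | 0.7 |
| red | 6.00 | 94.3 | 7.1 | 0.5 |
| red | 10.0 | 89.0 | 13.9 | 0 |
| red | 15.0 | 82.9 | 16.8 | 0 |
| red | 25.0 | 73.2 | 26.9 | 0.4 |

(standard deviation of a reading: 1 percentage point)

- the share counts what is present at the end, not what went on to other products

1. the flask with the highest share of Z in all that became Z or J ("all alike" if they lie within 1.5 percentage points) (ash / oak / elm / all alike)
2. share of Z in all that became Z or J, ash
3. share of Z in all that became Z or J, oak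
4. share of Z in all that became Z or J, elm

Now turn the question round. For ash to stand level with a nearly untouched flask, it could spend about 0.0151 lifetimes, yet ash spends 0.376, so "all alike" is out. For a hotter flask to lead, k would have to fall with heat, but the green run, from its last and rough reading, gives 2.59 × 10⁻⁴ /h at 10 °C, and red's k is 48.3 times that, though these runs differ in their charge of X as well as in temperature.

A straight line of ln k against temperature, taking the charge of X to have no effect on k, gives me these shares: ash 68.7%, elm 98.3%, and oak 0.0235%, which is hardly any. So elm stands highest.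

The forecast chose elm, with 70% for ash, 2% for oak, above my figure, and 98% for elm, on the ground that “Z then slowly turns into J”.

The flasks give elm as the highest, with 68.6% for ash, 0.681% for oak and 98.1% for elm.

    X + Z → 2 Z (k = 2.10 /M/min, Ea = 55.0 kJ/mol)
    Z ⇌ J (K = 770, k = 2.10 × 10⁻⁴ /min, Ea = 110 kJ/mol, ΔH = −1.00 kJ/mol)
    X → Z (k = 2.80 × 10⁻⁵ /min, Ea = 112 kJ/mol)
    Z → G (k = 9.00 × 10⁻⁷ /min, Ea = 125 kJ/mol)
    (constants at 35 °C)

In ash at 30.0 h, the forward step from Z into J uses Z 230 times as fast as the step into G, and G holds 0.136% of the X charged against 31.7% as J. Counting lifetimes with k, ash's 0.376 leaves 68.7% against the 68.6% it shows, and the same flask read at 8.0 h spends 0.100 lifetimes, which leaves 90.5% against its 90.5%.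

(Readings and results are simulated for an exercise; the scatter is artificial.)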